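**Analysis of the target**

Isodihydromaldoxin (23) is a diaryl ether. Two benzene rings, ring A and ring B, are joined by one oxygen between C2 of ring A and C2' of ring B, and there is no other ring. Ring A is a methyl benzoate (ester on C1) with the ether oxygen on C2, a methoxy group on C3 and a free phenol on C5. Ring B is a benzoic acid (carboxyl on C1') flanked by the ether oxygen on C2' and a phenol on C6', with chlorine on C5' and methyl on C4', so that only C3' carries hydrogen. The molecule has no stereocentre, and with three ortho substituents around the ether the aryl–oxygen bonds are expected to rotate freely, so nothing stereochemical has to be set. Sensitive points are the electron-rich salicylic acid of ring B (prone to decarboxylation on heating in acid), the p-alkoxyphenol of ring A (oxidisable), the aryl chloride (lost under hydrogenolysis), and the coexistence of a free acid on one ring with a methyl ester on the other. The difficulty is the ether bond between two electron-rich, ortho-crowded rings, where substitution and copper-mediated couplings are weakest, together with the contiguous C6'–C1'–C2' array of ring B. The strategy rests on that array: oxygen on C6', carbon on C1' and aryloxy on C2' is the pattern left when a 3-alkoxyaryne (triple bond C1'–C2', alkoxy on C6') takes up a nucleophile at the remote carbon and an electrophile at the carbon next to the alkoxy group.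

**Retrosynthetic reasoning**

From 23 back to 22, no skeletal bond is cut; the two phenols are masked as methoxymethyl ethers. The ether on C6' is needed anyway to steer the aryne step and the silylation before it, and using the same group on the C5 oxygen of ring A lets one acid-catalysed acetal exchange finish the synthesis. The forward step has to cleave two acetals without esterifying the hindered ring B acid.

From 22 back to 21, the bond between C1 of ring A and its ester carbon is cut, leaving a bromine. An ester in this position during the aryne step would sit six atoms from the C1' carbanion and would be attacked by it, closing a xanthone. Bromine is inert to that closure and is turned into the ester afterwards by palladium-catalysed alkoxycarbonylation. The gain is that the two carboxyl groups are never equivalent: the ring B carboxyl is already a free acid when the ring A carboxyl is made as its methyl ester.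

From 21 back to 11, 17 and 18, two bonds are cut at neighbouring carbons of ring B: the ether bond C2'–O and the bond from C1' to the carboxyl carbon. This is the only place where one event can form both the hindered ether and the crowded C–C bond, and it reduces the target to two phenol-derived fragments and carbon dioxide (18). In the forward direction the silyl triflate 11 must release the aryne 20, the phenoxide 19 made from 17 must add at C2' and not at C1', and the C1' anion must take up 18 before anything else reaches it.

From 11 back to 9, 6 and 5, the triflate and the silyl group are removed. The C–Si bond sits between two oxygens, which is the ideal site for directed ortho-metalation, so 5 is converted into a secondary carbamate 6 that cooperates with the MOM ether in directing lithiation. After silylation to 9 the carbamate is unmasked and exchanged for the triflate.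

From 5 back to 4, 2, 3 and 1, the phenolic C–O bond is cut. That oxygen stands meta to both the MOM ether and the methyl group of 2, the one position with no ortho neighbour, which is where sterically controlled C–H borylation with 3 places boron. Oxidation of 4 then gives 5, and 2 is the MOM ether of the commercial phenol 1, which already carries chlorine and methyl in the right places.

From 17 back to 16, 15, 13 and 12, the para oxygen of ring A is traced to the aldehyde carbon of 5-bromovanillin (12), which supplies the bromine, the methoxy group and the hindered phenol in the final arrangement. Silylation of that phenol (13), Baeyer–Villiger excision of the formyl carbon (15), MOM protection (16) and desilylation give 17 with only the nucleophilic oxygen free.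

**Alternatives that were turned down**

Alternative 1: Ring B is cut at C6'–C1' and C2'–C3'. The four carbons C3' to C6' come from 2-chloro-3-methylcyclobut-2-en-1-one (A2) and the two carbons C1' and C2' from the aryloxyalkyne A3, which already carries ring A. On heating, A2 would open to a chlorovinylketene that adds to A3; the new cyclobutenone reopens and closes by six-electron electrocyclisation to the phenol A1 (Danheiser benzannulation). In its favour, the substitution pattern of ring B is fixed by connectivity and by the strong polarity of the ynol ether, not by aryne distortion. The neutral thermal conditions also tolerate the ring A ester, so no later carbonylation is needed, and the C6' phenol emerges free. On these points it is stronger than the chosen route. Against it, C1' arrives as a silyloxymethyl group, so desilylation and two oxidations must be run beside a free electron-rich phenol. The benzyl ether on ring A must later be removed without reducing the C5'–Cl bond. A3 is an alkynyl ether of a di-ortho-substituted, ester-bearing phenol, and the usual access through a dichlorovinyl ether and strong base clashes with that ester. A2 is a non-stock 4-unsubstituted halocyclobutenone whose vinylketene can dimerise. The chosen route installs C1' directly as the acid from stable fragments and needs two steps after its key step where A1 needs at least four.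

Alternative 2: Ring B is cut at C1'–C2' and C3'–C4'. The pyrone A5 supplies C1', C6', C5' and C4' with all their substituents and the aryl ethynyl ether A6 supplies C2' and C3'. An inverse-demand Diels–Alder reaction followed by loss of carbon dioxide (18) from the bridged lactone would give A4. In its favour, the C1' carboxyl arrives in the right oxidation state and the two carboxyl groups are distinguished from the outset (benzyl against methyl ester); on that point it equals the chosen route. Against it, A5 carries a donor oxygen on C4 and a methyl group on the very terminus (C6) that must bond to the alkyne. Both lower its reactivity as an electron-poor diene, so temperatures would be needed at which the terminal ynol ether A6 is unlikely to survive. Regiochemistry depends on the ester polarisation outweighing that steric bias. Three benzyl groups must finally be removed beside an aryl chloride, and A5 and A6 each need their own multi-step preparation, A6 sharing the problem of A3. The chosen route offers fewer steps, no hydrogenolysis and fragments that are stable phenol derivatives.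

Alternative 3: Both aryl–carboxyl bonds are cut and the ether is kept. The bromo diaryl ether A8 would undergo bromine–lithium exchange at C1 of ring A, a second alkyllithium with a diamine would lithiate ring B at C1' between the ether oxygen and the MOM ether, and carbon dioxide (18) would quench both carbanions to the diacid A7. In its favour, every operation belongs to a well-established reaction class, the same MOM ether directs the metalation, and acidic methanol could in principle finish the synthesis from A7 in one step. On precedent this is stronger than the chosen key step, and it serves as the fallback for that step below. Against it, A8 must first be made, which brings back the hindered ether problem. The second lithiation must choose C1' over the ring A positions flanked by oxygen and must not be undone by proton transfer between the rings. The two carboxyl groups are born identical and have to be told apart afterwards by a rate difference in esterification alone. The chosen strategy forms the ether and the C1' carboxyl in one operation and differentiates the two carboxyl groups by construction.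

Key step: step 11

Remark on the chemistry: the target has no stereocentre and the diaryl ether is taken as conformationally mobile, so no stereodescriptor appears in any name or SMILES.

**Route**

Step 1
Reactants: 1 2-chloro-3-methylphenol
Product: 2 2-chloro-1-(methoxymethoxy)-3-methylbenzene
Conditions: NaH, MOMCl, THF, 0 °C to rt
Reagents that add atoms: chloromethyl methyl ether (MOMCl) COCCl
Why: O-alkylation of the sodium phenoxide by the reactive α-chloro ether (Williamson-type acetal formation); the ortho chlorine does not hinder it.

Step 2
Reactants: 2 2-chloro-1-(methoxymethoxy)-3-methylbenzene; 3 bis(pinacolato)diboron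
Product: 4 2-[4-chloro-3-(methoxymethoxy)-5-methylphenyl]-4,4,5,5-tetramethyl-1,3,2-dioxaborolane
Conditions: [Ir(cod)(OMe)]2 (cat.), 4,4'-di-tert-butyl-2,2'-bipyridine, THF, 80 °C
Reagents that add atoms: none
Why: Iridium-catalysed aromatic C–H borylation is sterically controlled, and the only C–H bond of 2 without an ortho substituent is the one meta to both the MOM ether and the methyl group; the aryl chloride is tolerated.

Step 3
Reactants: 4 2-[4-chloro-3-(methoxymethoxy)-5-methylphenyl]-4,4,5,5-tetramethyl-1,3,2-dioxaborolane
Product: 5 4-chloro-3-(methoxymethoxy)-5-methylphenol
Conditions: H2O2 (30% aq.), NaOH, THF, 0 °C; aq. NH4Cl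
Reagents that add atoms: hydrogen peroxide OO
Why: Oxidation of the arylboronate by hydroperoxide with 1,2-migration of the aryl group from boron to oxygen; the basic medium leaves the MOM ether intact.

Step 4
Reactants: 5 4-chloro-3-(methoxymethoxy)-5-methylphenol
Product: 6 4-chloro-3-(methoxymethoxy)-5-methylphenyl N-(propan-2-yl)carbamate
Conditions: i-PrNCO, Et3N (cat.), CH2Cl2, rt
Reagents that add atoms: isopropyl isocyanate CC(C)N=C=O
Why: Base-catalysed addition of the phenol to the isocyanate gives the secondary carbamate, a strong ortho-directing group that can later be removed under mild base.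

Step 5
Reactants: 6 4-chloro-3-(methoxymethoxy)-5-methylphenyl N-(propan-2-yl)carbamate
Product: 9 4-chloro-3-(methoxymethoxy)-5-methyl-2-(trimethylsilyl)phenyl N-(propan-2-yl)carbamate, via N-silyl carbamate 7 (not isolated), via N-silyl C-silyl carbamate 8 (not isolated)
Conditions: TMSOTf, TMEDA, Et2O, 0 °C to rt; n-BuLi, TMEDA, −78 °C; TMSCl, −78 °C to rt; aq. NH4Cl
Reagents that add atoms: chlorotrimethylsilane C[Si](C)(C)Cl; trimethylsilyl triflate C[Si](C)(C)OS(=O)(=O)C(F)(F)F (its silyl group is found only in 7 and 8)
Why: Directed ortho-metalation of the carbamate after in situ N-silylation: the position between the carbamate oxygen and the MOM ether is activated by both groups and is lithiated in preference to the position next to the methyl group; the aryllithium is silylated and the N–Si bond is hydrolysed on work-up.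

Step 6
Reactants: 9 4-chloro-3-(methoxymethoxy)-5-methyl-2-(trimethylsilyl)phenyl N-(propan-2-yl)carbamate
Product: 11 4-chloro-3-(methoxymethoxy)-5-methyl-2-(trimethylsilyl)phenyl trifluoromethanesulfonate, via silylphenol 10 (not isolated)
Conditions: Et2NH, DBU, MeCN, 40 °C; then PhNTf2, rt
Reagents that add atoms: N-phenylbis(trifluoromethanesulfonimide) O=S(=O)(N(c1ccccc1)S(=O)(=O)C(F)(F)F)C(F)(F)F
Why: Deprotonation of the carbamate N–H triggers E1cB loss of isopropyl isocyanate (scavenged by diethylamine as a urea), and the phenoxide so released is O-triflated in the same flask; MOM ether, chloride and C–Si bond are untouched.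

Step 7
Reactants: 12 5-bromovanillin (3-bromo-4-hydroxy-5-methoxybenzaldehyde)
Product: 13 3-bromo-5-methoxy-4-{[tri(propan-2-yl)silyl]oxy}benzaldehyde
Conditions: TIPSCl, imidazole, DMF, rt to 40 °C
Reagents that add atoms: chlorotri(propan-2-yl)silane CC(C)[Si](Cl)(C(C)C)C(C)C
Why: Imidazole-mediated silylation of the acidic phenol; the bulky silyl ether is chosen to survive the peracid and the mild methanolysis of the next step.

Step 8
Reactants: 13 3-bromo-5-methoxy-4-{[tri(propan-2-yl)silyl]oxy}benzaldehyde
Product: 15 3-bromo-5-methoxy-4-{[tri(propan-2-yl)silyl]oxy}phenol, via aryl formate 14 (not isolated)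
Conditions: mCPBA, CH2Cl2, 0 °C to rt; then Et3N (cat.), MeOH, rt
Reagents that add atoms: 3-chloroperbenzoic acid OOC(=O)c1cccc(Cl)c1
Why: Baeyer–Villiger oxidation of an aryl aldehyde whose para oxygen makes the aryl group the migrating group, giving the aryl formate; this very labile ester is cleaved by methanol under conditions that leave the aryl silyl ether in place.

Step 9
Reactants: 15 3-bromo-5-methoxy-4-{[tri(propan-2-yl)silyl]oxy}phenol
Product: 16 [2-bromo-6-methoxy-4-(methoxymethoxy)phenoxy]tri(propan-2-yl)silane
Conditions: MOMCl, i-Pr2NEt, CH2Cl2, 0 °C to rt
Reagents that add atoms: chloromethyl methyl ether (MOMCl) COCCl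
Why: Amine-mediated O-alkylation of the unhindered phenol by the α-chloro ether; the silyl ether is stable to these conditions.

Step 10
Reactants: 16 [2-bromo-6-methoxy-4-(methoxymethoxy)phenoxy]tri(propan-2-yl)silane
Product: 17 2-bromo-6-methoxy-4-(methoxymethoxy)phenol
Conditions: TBAF, AcOH, THF, 0 °C
Reagents that add atoms: none
Why: Fluoride cleaves the Si–O bond (strong Si–F bond) and the acetic acid buffer protonates the phenoxide; the MOM ether and the aryl bromide are inert.

Step 11
Reactants: 11 4-chloro-3-(methoxymethoxy)-5-methyl-2-(trimethylsilyl)phenyl trifluoromethanesulfonate; 17 2-bromo-6-methoxy-4-(methoxymethoxy)phenol; 18 carbon dioxide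
Product: 21 6-[2-bromo-6-methoxy-4-(methoxymethoxy)phenoxy]-3-chloro-2-(methoxymethoxy)-4-methylbenzoic acid, via potassium phenoxide 19 (not isolated), via aryne 20 (not isolated)
Conditions: 17, KH, THF, 0 °C; then 18-crown-6, KF, CO2 (1 atm), 11 added slowly, 0 °C to rt; cold dilute HCl to pH 3
Reagents that add atoms: none
Why: Proposed new method: fluoride (KF made soluble by 18-crown-6) attacks the silicon of 11 and triflate leaves, giving the 3-alkoxyaryne 20 with its formal triple bond between C1' and C2'; the potassium phenoxide 19 adds through oxygen at C2', and the C1' aryl anion so formed, held next to the MOM ether, is carboxylated by dissolved CO2 to the potassium benzoate, which acidification converts into 21. The closest known reaction types are the fluoride-induced three-component coupling of 2-silylaryl triflates with amines and CO2 to give anthranilic acids and the fluoride-induced O-arylation of phenols by the same precursors; the new element is a preformed aprotic phenoxide as nucleophile, so that CO2 and not a proton ends the sequence. No ring is closed and no stereocentre is formed. Regioselectivity is required and comes from the MOM ether on C6': its inductive pull distorts the aryne so that C2' is the more electrophilic carbon and negative charge is best placed on C1', and C2' is also the less hindered end because C3' carries hydrogen. O-arylation is secured over C-arylation because both ortho positions and the para position of 19 are substituted. Carboxylation is secured over protonation by forming 19 with KH so that no O–H or N–H acid remains, by using THF and not acetonitrile, and by keeping CO2 at saturation while 11 is added slowly. Carrying ring A as the bromide removes the ortho carbonyl that the aryl anion would otherwise attack in a six-membered closure to a xanthone.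

Step 12
Reactants: 21 6-[2-bromo-6-methoxy-4-(methoxymethoxy)phenoxy]-3-chloro-2-(methoxymethoxy)-4-methylbenzoic acid
Product: 22 3-chloro-6-[2-methoxy-6-(methoxycarbonyl)-4-(methoxymethoxy)phenoxy]-2-(methoxymethoxy)-4-methylbenzoic acid
Conditions: Pd(OAc)2 (cat.), Xantphos, CO (1 atm), Et3N, MeOH/toluene, 80 °C; acidify to pH 3
Reagents that add atoms: carbon monoxide [C-]#[O+]; methanol CO
Why: Palladium-catalysed alkoxycarbonylation of an aryl bromide: oxidative addition of zerovalent palladium into the C–Br bond, CO insertion and methanolysis of the acylpalladium; the hindered electron-rich aryl chloride does not undergo oxidative addition with this catalyst, and the acid is carried as its triethylammonium salt.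

Step 13
Reactants: 22 3-chloro-6-[2-methoxy-6-(methoxycarbonyl)-4-(methoxymethoxy)phenoxy]-2-(methoxymethoxy)-4-methylbenzoic acid
Product: 23 isodihydromaldoxin (3-chloro-2-hydroxy-6-[4-hydroxy-2-methoxy-6-(methoxycarbonyl)phenoxy]-4-methylbenzoic acid)
Conditions: HCl in MeOH (about 1 M), rt
Reagents that add atoms: none
Why: Acid-catalysed acetal exchange transfers both methoxymethyl groups to methanol; the ring B acid, flanked by two ortho substituents, resists Fischer esterification at room temperature, and the ring A methyl ester is degenerate in methanol.

**Compound list**

1 | 2-chloro-3-methylphenol | Cc1cccc(O)c1Cl | starting material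
2 | 2-chloro-1-(methoxymethoxy)-3-methylbenzene | Cc1cccc(OCOC)c1Cl | intermediate
3 | bis(pinacolato)diboron | CC1(C)OB(OC1(C)C)B1OC(C)(C)C(C)(C)O1 | starting material
4 | 2-[4-chloro-3-(methoxymethoxy)-5-methylphenyl]-4,4,5,5-tetramethyl-1,3,2-dioxaborolane | Cc1cc(B2OC(C)(C)C(C)(C)O2)cc(OCOC)c1Cl | intermediate
5 | 4-chloro-3-(methoxymethoxy)-5-methylphenol | Cc1cc(O)cc(OCOC)c1Cl | intermediate
6 | 4-chloro-3-(methoxymethoxy)-5-methylphenyl N-(propan-2-yl)carbamate | Cc1cc(OC(=O)NC(C)C)cc(OCOC)c1Cl | intermediate
7 | 4-chloro-3-(methoxymethoxy)-5-methylphenyl N-(propan-2-yl)-N-(trimethylsilyl)carbamate | Cc1cc(OC(=O)N(C(C)C)[Si](C)(C)C)cc(OCOC)c1Cl | intermediate (not isolated)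
8 | 4-chloro-3-(methoxymethoxy)-5-methyl-2-(trimethylsilyl)phenyl N-(propan-2-yl)-N-(trimethylsilyl)carbamate | Cc1cc(OC(=O)N(C(C)C)[Si](C)(C)C)c([Si](C)(C)C)c(OCOC)c1Cl | intermediate (not isolated)
9 | 4-chloro-3-(methoxymethoxy)-5-methyl-2-(trimethylsilyl)phenyl N-(propan-2-yl)carbamate | Cc1cc(OC(=O)NC(C)C)c([Si](C)(C)C)c(OCOC)c1Cl | intermediate
10 | 4-chloro-3-(methoxymethoxy)-5-methyl-2-(trimethylsilyl)phenol | Cc1cc(O)c([Si](C)(C)C)c(OCOC)c1Cl | intermediate (not isolated)
11 | 4-chloro-3-(methoxymethoxy)-5-methyl-2-(trimethylsilyl)phenyl trifluoromethanesulfonate | C[Si](C)(C)c1c(OS(=O)(=O)C(F)(F)F)cc(C)c(Cl)c1OCOC | intermediate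
12 | 5-bromovanillin (3-bromo-4-hydroxy-5-methoxybenzaldehyde) | COc1cc(C=O)cc(Br)c1O | starting material
13 | 3-bromo-5-methoxy-4-{[tri(propan-2-yl)silyl]oxy}benzaldehyde | COc1cc(C=O)cc(Br)c1O[Si](C(C)C)(C(C)C)C(C)C | intermediate
14 | 3-bromo-5-methoxy-4-{[tri(propan-2-yl)silyl]oxy}phenyl formate | COc1cc(OC=O)cc(Br)c1O[Si](C(C)C)(C(C)C)C(C)C | intermediate (not isolated)
15 | 3-bromo-5-methoxy-4-{[tri(propan-2-yl)silyl]oxy}phenol | COc1cc(O)cc(Br)c1O[Si](C(C)C)(C(C)C)C(C)C | intermediate
16 | [2-bromo-6-methoxy-4-(methoxymethoxy)phenoxy]tri(propan-2-yl)silane | COCOc1cc(OC)c(O[Si](C(C)C)(C(C)C)C(C)C)c(Br)c1 | intermediate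
17 | 2-bromo-6-methoxy-4-(methoxymethoxy)phenol | Oc1c(Br)cc(OCOC)cc1OC | intermediate
18 | carbon dioxide | O=C=O | starting material
19 | potassium 2-bromo-6-methoxy-4-(methoxymethoxy)phenolate | [K+].[O-]c1c(Br)cc(OCOC)cc1OC | intermediate (not isolated)
20 | 4-chloro-3-(methoxymethoxy)-5-methylbenzyne (1,2-didehydrobenzene) | COCOC1=C(Cl)C(C)=CC#C1 | intermediate (not isolated)
21 | 6-[2-bromo-6-methoxy-4-(methoxymethoxy)phenoxy]-3-chloro-2-(methoxymethoxy)-4-methylbenzoic acid | OC(=O)c1c(OCOC)c(Cl)c(C)cc1Oc1c(Br)cc(OCOC)cc1OC | intermediate
22 | 3-chloro-6-[2-methoxy-6-(methoxycarbonyl)-4-(methoxymethoxy)phenoxy]-2-(methoxymethoxy)-4-methylbenzoic acid | OC(=O)c1c(OCOC)c(Cl)c(C)cc1Oc1c(C(=O)OC)cc(OCOC)cc1OC | intermediate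
23 | isodihydromaldoxin (3-chloro-2-hydroxy-6-[4-hydroxy-2-methoxy-6-(methoxycarbonyl)phenoxy]-4-methylbenzoic acid) | COC(=O)c1cc(O)cc(OC)c1Oc1cc(C)c(Cl)c(O)c1C(=O)O | target

**Step count and risks**

Total: 13 steps. Longest linear sequence: 9 steps (steps 1 to 6, then 11 to 13). The ring A branch (steps 7 to 10) joins at step 11.

Least certain steps:

Step 11 (key step, proposed new method). The most likely failure is that the C1' anion is quenched before it meets CO2: by protonation from traces of water, or by bromine transfer from ring A through a six-membered transition state. A second failure is that the phenoxide is partly tied up as its carbonate with CO2, which may arylate through the carbonate oxygen and rearrange to an aryl salicylate, an ester where the ether is wanted. The product carboxylate may also add to a second aryne. Fallback with known chemistry, setting out from 11 and 17: fluoride-induced O-arylation of the free phenol with protic termination (CsF, MeCN, rt) should give 1-bromo-2-[4-chloro-3-(methoxymethoxy)-5-methylphenoxy]-3-methoxy-5-(methoxymethoxy)benzene F1 (the same structure as A8). Bromine–lithium exchange on ring A (t-BuLi, THF, −78 °C), then lithiation of ring B at C1' between the two oxygens (s-BuLi, TMEDA, −78 °C) and a CO2 quench should give 2-[2-carboxy-4-chloro-3-(methoxymethoxy)-5-methylphenoxy]-3-methoxy-5-(methoxymethoxy)benzoic acid F2 (the same structure as A7). Methanolic HCl at 40 °C should then remove both MOM groups and esterify only the ring A acid, which has one ortho substituent, while the ring B acid with two is shielded. The fallback comes back to the route at 23.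

Step 5. The silyl triflate used for N-silylation is a Lewis acid that can open the aryl MOM acetal before the carbamate has consumed it; loss of this protecting group would remove both the second directing group and the later regiocontrol element. Fallback, setting out from 5: carbamoylation with ClCONEt2 (NaH, THF) to 4-chloro-3-(methoxymethoxy)-5-methylphenyl N,N-diethylcarbamate F3, which needs no N-protection. Lithiation with s-BuLi and TMEDA at −78 °C and a TMSCl quench should give 4-chloro-3-(methoxymethoxy)-5-methyl-2-(trimethylsilyl)phenyl N,N-diethylcarbamate F4, and LiAlH4 in THF cleaves the carbamate reductively. The fallback comes back to the route at 10, which is then isolated and triflated with PhNTf2 as in step 6.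

Step 12. Oxidative addition into the electron-rich, ortho-aryloxy bromide may be slow, and the free carboxylate can coordinate palladium or capture the acylpalladium, so hydrodebromination or stalling may compete with ester formation. Fallback, setting out from 21: the acid is masked with MOMCl and i-Pr2NEt as methoxymethyl 6-[2-bromo-6-methoxy-4-(methoxymethoxy)phenoxy]-3-chloro-2-(methoxymethoxy)-4-methylbenzoate F5. The same carbonylation on this neutral substrate should give methoxymethyl 3-chloro-6-[2-methoxy-6-(methoxycarbonyl)-4-(methoxymethoxy)phenoxy]-2-(methoxymethoxy)-4-methylbenzoate F6. Methanolic HCl then removes the MOM ester together with both MOM ethers, coming back to the route at 23.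

Step 8. The silyloxy group, flanked by bromine and methoxy, is twisted out of conjugation, so hydride migration (giving the benzoic acid) may compete with aryl migration, and the silyl ether may be partly lost in the methanolysis. Fallback, setting out from 12: Dakin oxidation of the free p-hydroxybenzaldehyde (H2O2, aq. NaOH), where the phenoxide makes aryl migration dominant, should give 2-bromo-6-methoxybenzene-1,4-diol F7. Formation of its dianion (NaH, 2.2 equiv, DMF, under argon) and addition of one equivalent of MOMCl should alkylate the more basic, unhindered oxygen, coming back to the route at 17.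

**Further compounds**

F1 | step 11 | 1-bromo-2-[4-chloro-3-(methoxymethoxy)-5-methylphenoxy]-3-methoxy-5-(methoxymethoxy)benzene | COCOc1cc(OC)c(Oc2cc(C)c(Cl)c(OCOC)c2)c(Br)c1
F2 | step 11 | 2-[2-carboxy-4-chloro-3-(methoxymethoxy)-5-methylphenoxy]-3-methoxy-5-(methoxymethoxy)benzoic acid | OC(=O)c1cc(OCOC)cc(OC)c1Oc1cc(C)c(Cl)c(OCOC)c1C(=O)O
F3 | step 5 | 4-chloro-3-(methoxymethoxy)-5-methylphenyl N,N-diethylcarbamate | CCN(CC)C(=O)Oc1cc(C)c(Cl)c(OCOC)c1
F4 | step 5 | 4-chloro-3-(methoxymethoxy)-5-methyl-2-(trimethylsilyl)phenyl N,N-diethylcarbamate | CCN(CC)C(=O)Oc1cc(C)c(Cl)c(OCOC)c1[Si](C)(C)C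
F5 | step 12 | methoxymethyl 6-[2-bromo-6-methoxy-4-(methoxymethoxy)phenoxy]-3-chloro-2-(methoxymethoxy)-4-methylbenzoate | COCOC(=O)c1c(OCOC)c(Cl)c(C)cc1Oc1c(Br)cc(OCOC)cc1OC
F6 | step 12 | methoxymethyl 3-chloro-6-[2-methoxy-6-(methoxycarbonyl)-4-(methoxymethoxy)phenoxy]-2-(methoxymethoxy)-4-methylbenzoate | COCOC(=O)c1c(OCOC)c(Cl)c(C)cc1Oc1c(C(=O)OC)cc(OCOC)cc1OC
F7 | step 8 | 2-bromo-6-methoxybenzene-1,4-diol | COc1cc(O)cc(Br)c1O
A1 | alternative 1 | methyl 5-(benzyloxy)-2-{2-[(tert-butyldimethylsilyloxy)methyl]-4-chloro-3-hydroxy-5-methylphenoxy}-3-methoxybenzoate | COC(=O)c1cc(OCc2ccccc2)cc(OC)c1Oc1cc(C)c(Cl)c(O)c1CO[Si](C)(C)C(C)(C)C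
A2 | alternative 1 | 2-chloro-3-methylcyclobut-2-en-1-one | CC1=C(Cl)C(=O)C1
A3 | alternative 1 | methyl 5-(benzyloxy)-2-({3-[(tert-butyldimethylsilyl)oxy]prop-1-yn-1-yl}oxy)-3-methoxybenzoate | COC(=O)c1cc(OCc2ccccc2)cc(OC)c1OC#CCO[Si](C)(C)C(C)(C)C
A4 | alternative 2 | benzyl 2-(benzyloxy)-6-[4-(benzyloxy)-2-methoxy-6-(methoxycarbonyl)phenoxy]-3-chloro-4-methylbenzoate | COC(=O)c1cc(OCc2ccccc2)cc(OC)c1Oc1cc(C)c(Cl)c(OCc2ccccc2)c1C(=O)OCc1ccccc1
A5 | alternative 2 | benzyl 4-(benzyloxy)-5-chloro-6-methyl-2-oxo-2H-pyran-3-carboxylate | O=C1OC(C)=C(Cl)C(OCc2ccccc2)=C1C(=O)OCc1ccccc1
A6 | alternative 2 | methyl 5-(benzyloxy)-2-(ethynyloxy)-3-methoxybenzoate | COC(=O)c1cc(OCc2ccccc2)cc(OC)c1OC#C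
A7 | alternative 3 | 2-[2-carboxy-4-chloro-3-(methoxymethoxy)-5-methylphenoxy]-3-methoxy-5-(methoxymethoxy)benzoic acid | OC(=O)c1cc(OCOC)cc(OC)c1Oc1cc(C)c(Cl)c(OCOC)c1C(=O)O
A8 | alternative 3 | 1-bromo-2-[4-chloro-3-(methoxymethoxy)-5-methylphenoxy]-3-methoxy-5-(methoxymethoxy)benzene | COCOc1cc(OC)c(Oc2cc(C)c(Cl)c(OCOC)c2)c(Br)c1
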